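**Plan**
- The target is a 3,5,7-trihydroxyflavone whose B ring is the benzene ring of a trans-(2R,3S)-2-guaiacyl-3-hydroxymethyl-2,3-dihydrobenzofuran. In that bicycle (O1, C2, C3, C3a, C4–C7, C7a) the free hydroxyl on C7 sits beside the O1-bearing C7a and C4 carries the chromone carbon. This is the pattern a furan–alkynyl ether benzannulation gives from a 3-substituted furan tethered through its C2.
- Retrosynthesis cuts (a) the pyranone ring (its O1–C2 bond and C3 hydroxyl) back through flavone and chalcone to a C4 aldehyde and a phloroacetophenone ether; (b) C3a–C7a and C6–C7 of the benzofuran, with the C7 oxygen returned to a furan, which opens the benzene and dihydrofuran rings to the ethynyl ether of a 2-furyl carbinol; (c) the C2–C3 bond as an aldol between O-benzylvanillin and a furylacetyl imide.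
- Forward: the bought furan is extended at C2 (lithiation, ethylene oxide, oxidation, imide), the chain is joined by the aldol, the secondary alcohol becomes the ethynyl ether, and gold closes the dihydrofuran and benzene rings in one step. The chromone ring is then built on C4 (chalcone, flavone, flavonol) and all benzyl ethers are removed.
- Stereochemistry: both stereocentres come from one boron syn-aldol under (R)-4-benzyloxazolidinone control. The syn pair becomes the trans C2/C3 pair of the ring, and no later step breaks a bond at either centre.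

Key step: step 9

Remark on the chemistry: 7 and 10 are bought as such; the ethynyl ether 18 is a labile secondary benzylic ynol ether, so it is kept below 0 °C and cyclised on the day it is made.

**Route**

Step 1
Reactants: 1 furan-3-carbaldehyde
Product: 2 2-(furan-3-yl)-1,3-dioxolane
Conditions: ethylene glycol, TsOH·H2O (cat.), toluene, reflux, Dean–Stark
Reagents that add atoms: ethylene glycol, OCCO
Why: Acid-catalysed acetalisation with azeotropic removal of water masks the aldehyde as a dioxolane that withstands the organolithium, hydride and alkoxide steps ahead and later directs metalation.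

Step 2
Reactants: 2 2-(furan-3-yl)-1,3-dioxolane
Product: 4 2-[3-(1,3-dioxolan-2-yl)furan-2-yl]ethanol, via 2-lithiofuran acetal 3 (not isolated)
Conditions: n-BuLi, THF, −78 → −20 °C; ethylene oxide, −78 °C → rt; H2O
Reagents that add atoms: ethylene oxide, C1CO1
Why: Directed lithiation removes the furan α-proton at C2, the one flanked by the ring oxygen and the chelating acetal, and the 2-furyllithium opens ethylene oxide (epoxide alkylation) to install the two-carbon arm.

Step 3
Reactants: 4 2-[3-(1,3-dioxolan-2-yl)furan-2-yl]ethanol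
Product: 6 [3-(1,3-dioxolan-2-yl)furan-2-yl]acetic acid, via furylacetaldehyde 5 (not isolated)
Conditions: TEMPO (cat.), PhI(OAc)2 (2.2 equiv), MeCN/aq. pH 7 phosphate buffer, 0 °C → rt; citric acid to pH 4 at 0 °C, extract, use at once
Reagents that add atoms: water, O
Why: Oxoammonium oxidation (TEMPO/PhI(OAc)2) in buffered aqueous acetonitrile takes the primary alcohol through the aldehyde hydrate to the acid without metal oxidants or strong acid, which the furan and the acetal should tolerate.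

Step 4
Reactants: 6 [3-(1,3-dioxolan-2-yl)furan-2-yl]acetic acid; 7 (4R)-4-benzyl-1,3-oxazolidin-2-one
Product: 9 (4R)-4-benzyl-3-{[3-(1,3-dioxolan-2-yl)furan-2-yl]acetyl}-1,3-oxazolidin-2-one, via mixed pivalic anhydride 8 (not isolated)
Conditions: PivCl, Et3N, THF, −20 °C; then 7, LiCl, −20 °C → rt
Reagents that add atoms: none
Why: N-acylation of the oxazolidinone through the mixed pivalic anhydride with LiCl activation (mixed-anhydride imide formation) avoids an acid chloride, whose HCl the acetal would not survive.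

Step 5
Reactants: 9 (4R)-4-benzyl-3-{[3-(1,3-dioxolan-2-yl)furan-2-yl]acetyl}-1,3-oxazolidin-2-one; 10 4-(benzyloxy)-3-methoxybenzaldehyde
Product: 12 (4R)-4-benzyl-3-[(2S,3R)-3-[4-(benzyloxy)-3-methoxyphenyl]-2-[3-(1,3-dioxolan-2-yl)furan-2-yl]-3-hydroxypropanoyl]-1,3-oxazolidin-2-one, via boron Z-enolate 11 (not isolated)
Conditions: Bu2BOTf, i-Pr2NEt, CH2Cl2, −78 → 0 °C; 10, −78 → 0 °C; pH 7 buffer, MeOH, 30% H2O2, 0 °C
Reagents that add atoms: none
Why: Evans boron syn-aldol, in which the Z-enolate reacts through a Zimmerman–Traxler chair on the enolate face away from the auxiliary benzyl group, should set the 2S,3R syn pair (the later C3 and C2 of the dihydrobenzofuran) in one step.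

Step 6
Reactants: 12 the syn-aldol imide
Product: 13 (1R,2S)-1-[4-(benzyloxy)-3-methoxyphenyl]-2-[3-(1,3-dioxolan-2-yl)furan-2-yl]propane-1,3-diol
Conditions: LiBH4, MeOH (1 equiv), THF, 0 °C
Reagents that add atoms: none
Why: Reductive removal of the oxazolidinone with LiBH4 (imide-selective hydride reduction) should give the 1,3-diol and return the auxiliary, the low temperature guarding against retro-aldol and α-epimerisation.

Step 7
Reactants: 13 (1R,2S)-1-[4-(benzyloxy)-3-methoxyphenyl]-2-[3-(1,3-dioxolan-2-yl)furan-2-yl]propane-1,3-diol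
Product: 15 (1R,2S)-3-(benzyloxy)-1-[4-(benzyloxy)-3-methoxyphenyl]-2-[3-(1,3-dioxolan-2-yl)furan-2-yl]propan-1-ol, via stannylene acetal 14 (not isolated)
Conditions: Bu2SnO, toluene, reflux, Dean–Stark; then BnBr, Bu4NBr (cat.), 80 °C
Reagents that add atoms: benzyl bromide, BrCc1ccccc1
Why: Stannylene-acetal-mediated regioselective O-alkylation benzylates the less hindered primary oxygen and leaves the secondary benzylic hydroxyl free, and a benzyl ether, unlike a silyl ether, cannot migrate to the neighbouring alkoxide in step 8.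

Step 8
Reactants: 15 (1R,2S)-3-(benzyloxy)-1-[4-(benzyloxy)-3-methoxyphenyl]-2-[3-(1,3-dioxolan-2-yl)furan-2-yl]propan-1-ol
Product: 18 2-{2-[(1R,2S)-3-(benzyloxy)-1-[4-(benzyloxy)-3-methoxyphenyl]-1-(ethynyloxy)propan-2-yl]furan-3-yl}-1,3-dioxolane, via dichlorovinyl ether 16 (not isolated), via lithium alkynyl ether 17 (not isolated)
Conditions: KH, THF, 0 °C; Cl2C=CHCl, −50 °C → rt; then n-BuLi (2.5 equiv), −78 → −40 °C; MeOH, −78 °C; cold work-up, filtration through Et3N-deactivated silica
Reagents that add atoms: trichloroethylene, ClC=C(Cl)Cl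
Why: In this trichloroethylene ynol ether synthesis the potassium alkoxide adds to dichloroacetylene formed in situ, n-BuLi then eliminates HCl and exchanges the remaining chlorine for lithium, and protonation gives the terminal ethynyl ether with the carbinol C–O bond, and thus both stereocentres, untouched.

Step 9
Reactants: 18 the ethynyl ether
Product: 19 (2R,3S)-3-[(benzyloxy)methyl]-2-[4-(benzyloxy)-3-methoxyphenyl]-4-(1,3-dioxolan-2-yl)-2,3-dihydro-1-benzofuran-7-ol
Conditions: (Ph3P)AuNTf2 (2 mol %), 4 Å MS, CH2Cl2 (0.02 M), 0 °C → rt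
Reagents that add atoms: none
Why: The cationic monovalent gold complex binds the electron-rich ethynyl ether, the furan C2=C3 bond attacks the oxygen-bearing alkyne carbon to give a cyclopropyl gold carbene, this opens with cleavage of the furan C2–O bond to a gold carbene conjugated with a dienal, the aldehyde oxygen closes onto the carbene carbon to an oxepine, and its arene oxide valence isomer opens to the phenol with the oxygen on the former terminal alkyne carbon (C7). The closest known reaction type is the gold-catalysed furan–yne phenol synthesis, which with ethynyl ethers of 2-(furan-2-yl)ethanols gives 2,3-dihydrobenzofuran-7-ols at room temperature. The dihydrofuran ring closes by 5-exo-dig attack of furan C2 on the activated alkyne (C3a–C7a bond), and the benzene ring closes by 6π electrocyclisation of the oxepine to the arene oxide (C6–C7 bond), followed by epoxide opening and tautomerisation. No stereocentre is formed: C2 and C3 are the tether carbons set in step 5, no bond to either is broken, and the syn pair becomes the trans pair of the ring. The step needs regioselectivity (hydroxyl on C7, carbon on C4), which is fixed by the polarisation of the ynol ether (attack at the oxygen-bearing carbon) and by the acetal sitting on furan C3, and chemoselectivity for the furan over the guaiacyl ring, which rests on the much higher nucleophilicity of the 2-alkylfuran. Low temperature, a silver-free non-acidic catalyst, dilution and molecular sieves are chosen so that the benzylic C–O bond does not ionise and the ynol ether is not hydrated.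

Step 10
Reactants: 19 the dihydrobenzofuran-7-ol
Product: 20 2-{(2R,3S)-7-(benzyloxy)-3-[(benzyloxy)methyl]-2-[4-(benzyloxy)-3-methoxyphenyl]-2,3-dihydro-1-benzofuran-4-yl}-1,3-dioxolane
Conditions: BnBr, K2CO3, DMF, rt
Reagents that add atoms: benzyl bromide, BrCc1ccccc1
Why: Williamson etherification caps the C7 phenol, which as a phenoxide para to the C4 aldehyde would otherwise shut down the condensation of step 13.

Step 11
Reactants: 20 the benzylated acetal
Product: 21 (2R,3S)-7-(benzyloxy)-3-[(benzyloxy)methyl]-2-[4-(benzyloxy)-3-methoxyphenyl]-2,3-dihydro-1-benzofuran-4-carbaldehyde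
Conditions: 1 M aq. HCl, THF, rt
Reagents that add atoms: water, O
Why: Acid-catalysed acetal hydrolysis of an aryl dioxolane para to an alkoxy group is fast in dilute acid at room temperature, conditions under which the benzyl ethers and the cyclic benzylic ether should persist.

Step 12
Reactants: 22 2',4',6'-trihydroxyacetophenone
Product: 23 1-[2,4-bis(benzyloxy)-6-hydroxyphenyl]ethanone
Conditions: BnBr (2.1 equiv), K2CO3, acetone, reflux
Reagents that add atoms: benzyl bromide, BrCc1ccccc1
Why: Williamson benzylation takes two of the three phenols, while the hydroxyl hydrogen-bonded to the acetyl carbonyl stays unreacted and is kept for ring closure.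

Step 13
Reactants: 21 the C4 aldehyde; 23 1-[2,4-bis(benzyloxy)-6-hydroxyphenyl]ethanone
Product: 24 (E)-1-[2,4-bis(benzyloxy)-6-hydroxyphenyl]-3-{(2R,3S)-7-(benzyloxy)-3-[(benzyloxy)methyl]-2-[4-(benzyloxy)-3-methoxyphenyl]-2,3-dihydro-1-benzofuran-4-yl}prop-2-en-1-one
Conditions: KOH, EtOH/THF, rt
Reagents that add atoms: none
Why: Claisen–Schmidt condensation (crossed aldol then dehydration) of the methyl ketone with the non-enolisable aldehyde should give the E-chalcone.

Step 14
Reactants: 24 the chalcone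
Product: 26 5,7-bis(benzyloxy)-2-{(2R,3S)-7-(benzyloxy)-3-[(benzyloxy)methyl]-2-[4-(benzyloxy)-3-methoxyphenyl]-2,3-dihydro-1-benzofuran-4-yl}-4H-chromen-4-one, via flavanone 25 (not isolated)
Conditions: I2 (10 mol %), DMSO, 120 °C
Reagents that add atoms: none
Why: Iodine-catalysed oxidative cyclisation of a 2'-hydroxychalcone closes the pyranone ring by 6-endo oxa-Michael addition to the flavanone, and α-iodination with loss of HI then gives the flavone while DMSO returns HI to I2.

Step 15
Reactants: 26 the flavone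
Product: 28 5,7-bis(benzyloxy)-2-{(2R,3S)-7-(benzyloxy)-3-[(benzyloxy)methyl]-2-[4-(benzyloxy)-3-methoxyphenyl]-2,3-dihydro-1-benzofuran-4-yl}-3-hydroxy-4H-chromen-4-one, via flavone epoxide 27 (not isolated)
Conditions: dimethyldioxirane (acetone solution, excess), CH2Cl2, 0 °C; then TsOH·H2O (cat.), rt
Reagents that add atoms: dimethyldioxirane, CC1(C)OO1
Why: Dimethyldioxirane epoxidation of the C2=C3 bond of the flavone followed by acid-catalysed epoxide opening and enolisation gives the 3-hydroxyflavone, a sequence that avoids the aurone pathway of direct chalcone oxidation.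

Step 16
Reactants: 28 the penta-O-benzyl flavonol
Product: 29 2-[(2R,3S)-7-hydroxy-2-(4-hydroxy-3-methoxyphenyl)-3-(hydroxymethyl)-2,3-dihydro-1-benzofuran-4-yl]-3,5,7-trihydroxy-4H-chromen-4-one (CNP0195987.1)
Conditions: H2 (1 atm), 10% Pd/C, THF/MeOH, rt
Reagents that add atoms: none
Why: Catalytic hydrogenolysis cleaves the four aryl benzyl ethers and the primary alkyl benzyl ether, while at one atmosphere and room temperature the chromone double bond and the ring benzylic C2–O1 bond should be left alone.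

**Compound list**

1 | furan-3-carbaldehyde | O=Cc1ccoc1 | starting material
2 | 2-(furan-3-yl)-1,3-dioxolane | C1COC(O1)c1ccoc1 | intermediate
3 | 2-lithio-3-(1,3-dioxolan-2-yl)furan (formed in situ) | [Li]c1occc1C1OCCO1 | intermediate
4 | 2-[3-(1,3-dioxolan-2-yl)furan-2-yl]ethanol | OCCc1occc1C1OCCO1 | intermediate
5 | [3-(1,3-dioxolan-2-yl)furan-2-yl]acetaldehyde (formed in situ) | O=CCc1occc1C1OCCO1 | intermediate
6 | [3-(1,3-dioxolan-2-yl)furan-2-yl]acetic acid | OC(=O)Cc1occc1C1OCCO1 | intermediate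
7 | (4R)-4-benzyl-1,3-oxazolidin-2-one | O=C1N[C@H](Cc2ccccc2)CO1 | starting material
8 | [3-(1,3-dioxolan-2-yl)furan-2-yl]acetic pivalic anhydride (formed in situ) | CC(C)(C)C(=O)OC(=O)Cc1occc1C1OCCO1 | intermediate
9 | (4R)-4-benzyl-3-{[3-(1,3-dioxolan-2-yl)furan-2-yl]acetyl}-1,3-oxazolidin-2-one | O=C(Cc1occc1C1OCCO1)N1[C@H](Cc2ccccc2)COC1=O | intermediate
10 | 4-(benzyloxy)-3-methoxybenzaldehyde (O-benzylvanillin) | COc1cc(C=O)ccc1OCc1ccccc1 | starting material
11 | dibutylboron (Z)-enolate of 9 (formed in situ) | CCCCB(CCCC)O/C(=C\c1occc1C1OCCO1)N1[C@H](Cc2ccccc2)COC1=O | intermediate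
12 | (4R)-4-benzyl-3-[(2S,3R)-3-[4-(benzyloxy)-3-methoxyphenyl]-2-[3-(1,3-dioxolan-2-yl)furan-2-yl]-3-hydroxypropanoyl]-1,3-oxazolidin-2-one | COc1cc([C@@H]([C@H](C(=O)N2[C@H](Cc3ccccc3)COC2=O)c2occc2C2OCCO2)O)ccc1OCc1ccccc1 | intermediate
13 | (1R,2S)-1-[4-(benzyloxy)-3-methoxyphenyl]-2-[3-(1,3-dioxolan-2-yl)furan-2-yl]propane-1,3-diol | COc1cc([C@@H]([C@H](CO)c2occc2C2OCCO2)O)ccc1OCc1ccccc1 | intermediate
14 | (4R,5S)-4-[4-(benzyloxy)-3-methoxyphenyl]-2,2-dibutyl-5-[3-(1,3-dioxolan-2-yl)furan-2-yl]-1,3,2-dioxastanninane (stannylene acetal of 13, formed in situ) | COc1cc([C@@H]([C@H](CO[Sn]2(CCCC)CCCC)c3occc3C3OCCO3)O2)ccc1OCc1ccccc1 | intermediate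
15 | (1R,2S)-3-(benzyloxy)-1-[4-(benzyloxy)-3-methoxyphenyl]-2-[3-(1,3-dioxolan-2-yl)furan-2-yl]propan-1-ol | COc1cc([C@@H]([C@H](COCc2ccccc2)c2occc2C2OCCO2)O)ccc1OCc1ccccc1 | intermediate
16 | (E)-1,2-dichlorovinyl ether of 15 at the C1 oxygen (1R,2S; formed in situ) | COc1cc([C@@H]([C@H](COCc2ccccc2)c2occc2C2OCCO2)O/C(Cl)=C\Cl)ccc1OCc1ccccc1 | intermediate
17 | 2-lithioethynyl ether of 15 at the C1 oxygen (1R,2S; formed in situ) | COc1cc([C@@H]([C@H](COCc2ccccc2)c2occc2C2OCCO2)OC#C[Li])ccc1OCc1ccccc1 | intermediate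
18 | 2-{2-[(1R,2S)-3-(benzyloxy)-1-[4-(benzyloxy)-3-methoxyphenyl]-1-(ethynyloxy)propan-2-yl]furan-3-yl}-1,3-dioxolane | COc1cc([C@@H]([C@H](COCc2ccccc2)c2occc2C2OCCO2)OC#C)ccc1OCc1ccccc1 | intermediate
19 | (2R,3S)-3-[(benzyloxy)methyl]-2-[4-(benzyloxy)-3-methoxyphenyl]-4-(1,3-dioxolan-2-yl)-2,3-dihydro-1-benzofuran-7-ol | COc1cc([C@@H]2Oc3c(O)ccc(C4OCCO4)c3[C@H]2COCc2ccccc2)ccc1OCc1ccccc1 | intermediate
20 | 2-{(2R,3S)-7-(benzyloxy)-3-[(benzyloxy)methyl]-2-[4-(benzyloxy)-3-methoxyphenyl]-2,3-dihydro-1-benzofuran-4-yl}-1,3-dioxolane | COc1cc([C@@H]2Oc3c(OCc4ccccc4)ccc(C4OCCO4)c3[C@H]2COCc2ccccc2)ccc1OCc1ccccc1 | intermediate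
21 | (2R,3S)-7-(benzyloxy)-3-[(benzyloxy)methyl]-2-[4-(benzyloxy)-3-methoxyphenyl]-2,3-dihydro-1-benzofuran-4-carbaldehyde | COc1cc([C@@H]2Oc3c(OCc4ccccc4)ccc(C=O)c3[C@H]2COCc2ccccc2)ccc1OCc1ccccc1 | intermediate
22 | 2',4',6'-trihydroxyacetophenone | CC(=O)c1c(O)cc(O)cc1O | starting material
23 | 1-[2,4-bis(benzyloxy)-6-hydroxyphenyl]ethanone | CC(=O)c1c(O)cc(OCc2ccccc2)cc1OCc1ccccc1 | intermediate
24 | (E)-1-[2,4-bis(benzyloxy)-6-hydroxyphenyl]-3-{(2R,3S)-7-(benzyloxy)-3-[(benzyloxy)methyl]-2-[4-(benzyloxy)-3-methoxyphenyl]-2,3-dihydro-1-benzofuran-4-yl}prop-2-en-1-one | COc1cc([C@@H]2Oc3c(OCc4ccccc4)ccc(/C=C/C(=O)c4c(O)cc(OCc5ccccc5)cc4OCc4ccccc4)c3[C@H]2COCc2ccccc2)ccc1OCc1ccccc1 | intermediate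
25 | 5,7-bis(benzyloxy)-2-{(2R,3S)-7-(benzyloxy)-3-[(benzyloxy)methyl]-2-[4-(benzyloxy)-3-methoxyphenyl]-2,3-dihydro-1-benzofuran-4-yl}chroman-4-one (flavanone, both C2 epimers, formed in situ) | COc1cc([C@@H]2Oc3c(OCc4ccccc4)ccc(C4CC(=O)c5c(OCc6ccccc6)cc(OCc6ccccc6)cc5O4)c3[C@H]2COCc2ccccc2)ccc1OCc1ccccc1 | intermediate
26 | 5,7-bis(benzyloxy)-2-{(2R,3S)-7-(benzyloxy)-3-[(benzyloxy)methyl]-2-[4-(benzyloxy)-3-methoxyphenyl]-2,3-dihydro-1-benzofuran-4-yl}-4H-chromen-4-one | COc1cc([C@@H]2Oc3c(OCc4ccccc4)ccc(-c4cc(=O)c5c(OCc6ccccc6)cc(OCc6ccccc6)cc5o4)c3[C@H]2COCc2ccccc2)ccc1OCc1ccccc1 | intermediate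
27 | 2,3-epoxide of flavone 26 (epoxide across chromone C2–C3, epimer mixture at the epoxide, formed in situ) | COc1cc([C@@H]2Oc3c(OCc4ccccc4)ccc(C45OC4C(=O)c4c(OCc6ccccc6)cc(OCc6ccccc6)cc4O5)c3[C@H]2COCc2ccccc2)ccc1OCc1ccccc1 | intermediate
28 | 5,7-bis(benzyloxy)-2-{(2R,3S)-7-(benzyloxy)-3-[(benzyloxy)methyl]-2-[4-(benzyloxy)-3-methoxyphenyl]-2,3-dihydro-1-benzofuran-4-yl}-3-hydroxy-4H-chromen-4-one | COc1cc([C@@H]2Oc3c(OCc4ccccc4)ccc(-c4oc5cc(OCc6ccccc6)cc(OCc6ccccc6)c5c(=O)c4O)c3[C@H]2COCc2ccccc2)ccc1OCc1ccccc1 | intermediate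
29 | 2-[(2R,3S)-7-hydroxy-2-(4-hydroxy-3-methoxyphenyl)-3-(hydroxymethyl)-2,3-dihydro-1-benzofuran-4-yl]-3,5,7-trihydroxy-4H-chromen-4-one | COc1cc([C@@H]2Oc3c(O)ccc(-c4oc5cc(O)cc(O)c5c(=O)c4O)c3[C@H]2CO)ccc1O | target

**Step count**

Total steps: 16. Longest linear sequence: 15 (steps 1–11 and 13–16, from furan-3-carbaldehyde); step 12 is a one-step side branch.

**Steps most likely to fail**

Step 8. The hindered secondary potassium alkoxide of 15 may add slowly to the dichloroacetylene formed from trichloroethylene, and the excess KH and n-BuLi may degrade the substrate before the two-stage sequence is complete. Fallback: the two alkyne carbons are built on the oxygen by carbonyl olefination instead of alkoxide addition. It sets out from 15, which is formylated (acetic formic anhydride, pyridine, 0 °C) to the formate F1. Dibromo-olefination of the formyl group (CBr4, PPh3, CH2Cl2, 0 °C → rt) gives the 2,2-dibromovinyl ether F2. Treatment of F2 with n-BuLi (2.2 equiv, THF, −78 °C) gives the lithium alkynyl ether 17 by elimination and bromine–lithium exchange. Protonation with MeOH at −78 °C then gives 18, where the route is rejoined.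

Step 9. The gold-activated ynol ether may ionise at the benzylic C–O bond and lose the tether, or the Lewis-acidic catalyst may strip the dioxolane before cyclisation and leave a 3-formylfuran too electron-poor to attack the alkyne. Fallback: the C4 carbon is carried through the key step as a silyloxymethyl group, which makes the furan a better nucleophile and removes the acid-labile acetal while the same bonds are formed. It sets out from 15 and comes back at 21:
- The acetal is hydrolysed (PPTS, acetone/H2O, 40 °C) to the hydroxy aldehyde F3 (open form of its lactol).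
- Reduction (NaBH4, MeOH, 0 °C) gives the furylmethanol diol F4.
- Silylation of the primary hydroxyl (TIPSCl, imidazole, DMF, 0 °C) gives the triisopropylsilyl ether F5.
- The protocol of step 8 leads through the dichlorovinyl ether F6 and the lithium alkynyl ether F7 to the ethynyl ether F8.
- The catalyst of step 9 should convert F8 into the dihydrobenzofuranol F9.
- Benzylation as in step 10 gives the benzyl ether F10.
- Desilylation (Bu4NF, THF, rt) gives the benzylic alcohol F11.
- MnO2 (CH2Cl2, rt) oxidises F11 to aldehyde 21.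

Step 14. In hot DMSO containing HI, the benzylic C2–O1 bond of the dihydrobenzofuran may open or epimerise and the benzyl ether peri to the carbonyl may be cleaved. Fallback: the pyranone ring is closed by acyl transfer and condensation instead of oxidation (Baker–Venkataraman route). It sets out from 21 and bypasses the chalcone:
- Oxidation (NaClO2, NaH2PO4, 2-methyl-2-butene, t-BuOH/H2O, 0 °C) gives the carboxylic acid F12.
- Esterification with the phenol of 23 (EDC·HCl, DMAP, CH2Cl2, rt) gives the aryl ester F13.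
- Base-induced O→C acyl shift (KOt-Bu, THF, 0 °C → rt) gives the 1,3-diketone F14.
- Cyclodehydration (TsOH·H2O cat., toluene, 60 °C) gives flavone 26, where the route is rejoined.

**Further compounds**

F1 | step 8 | (1R,2S)-3-(benzyloxy)-1-[4-(benzyloxy)-3-methoxyphenyl]-2-[3-(1,3-dioxolan-2-yl)furan-2-yl]propyl formate | COc1cc([C@@H]([C@H](COCc2ccccc2)c2occc2C2OCCO2)OC=O)ccc1OCc1ccccc1
F2 | step 8 | 2,2-dibromovinyl ether of 15 at the C1 oxygen (1R,2S) | COc1cc([C@@H]([C@H](COCc2ccccc2)c2occc2C2OCCO2)OC=C(Br)Br)ccc1OCc1ccccc1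
F3 | step 9 | (1R,2S)-3-(benzyloxy)-1-[4-(benzyloxy)-3-methoxyphenyl]-2-(3-formylfuran-2-yl)propan-1-ol (open form) | COc1cc([C@@H]([C@H](COCc2ccccc2)c2occc2C=O)O)ccc1OCc1ccccc1
F4 | step 9 | (1R,2S)-3-(benzyloxy)-1-[4-(benzyloxy)-3-methoxyphenyl]-2-[3-(hydroxymethyl)furan-2-yl]propan-1-ol | COc1cc([C@@H]([C@H](COCc2ccccc2)c2occc2CO)O)ccc1OCc1ccccc1
F5 | step 9 | (1R,2S)-3-(benzyloxy)-1-[4-(benzyloxy)-3-methoxyphenyl]-2-{3-[(triisopropylsilyloxy)methyl]furan-2-yl}propan-1-ol | COc1cc([C@@H]([C@H](COCc2ccccc2)c2occc2CO[Si](C(C)C)(C(C)C)C(C)C)O)ccc1OCc1ccccc1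
F6 | step 9 | (E)-1,2-dichlorovinyl ether of F5 at the C1 oxygen (1R,2S) | COc1cc([C@@H]([C@H](COCc2ccccc2)c2occc2CO[Si](C(C)C)(C(C)C)C(C)C)O/C(Cl)=C\Cl)ccc1OCc1ccccc1
F7 | step 9 | 2-lithioethynyl ether of F5 at the C1 oxygen (1R,2S) | COc1cc([C@@H]([C@H](COCc2ccccc2)c2occc2CO[Si](C(C)C)(C(C)C)C(C)C)OC#C[Li])ccc1OCc1ccccc1
F8 | step 9 | ethynyl ether of F5 at the C1 oxygen (1R,2S) | COc1cc([C@@H]([C@H](COCc2ccccc2)c2occc2CO[Si](C(C)C)(C(C)C)C(C)C)OC#C)ccc1OCc1ccccc1
F9 | step 9 | (2R,3S)-3-[(benzyloxy)methyl]-2-[4-(benzyloxy)-3-methoxyphenyl]-4-[(triisopropylsilyloxy)methyl]-2,3-dihydro-1-benzofuran-7-ol | COc1cc([C@@H]2Oc3c(O)ccc(CO[Si](C(C)C)(C(C)C)C(C)C)c3[C@H]2COCc2ccccc2)ccc1OCc1ccccc1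
F10 | step 9 | 7-O-benzyl ether of F9 (2R,3S) | COc1cc([C@@H]2Oc3c(OCc4ccccc4)ccc(CO[Si](C(C)C)(C(C)C)C(C)C)c3[C@H]2COCc2ccccc2)ccc1OCc1ccccc1
F11 | step 9 | {(2R,3S)-7-(benzyloxy)-3-[(benzyloxy)methyl]-2-[4-(benzyloxy)-3-methoxyphenyl]-2,3-dihydro-1-benzofuran-4-yl}methanol | COc1cc([C@@H]2Oc3c(OCc4ccccc4)ccc(CO)c3[C@H]2COCc2ccccc2)ccc1OCc1ccccc1
F12 | step 14 | (2R,3S)-7-(benzyloxy)-3-[(benzyloxy)methyl]-2-[4-(benzyloxy)-3-methoxyphenyl]-2,3-dihydro-1-benzofuran-4-carboxylic acid | COc1cc([C@@H]2Oc3c(OCc4ccccc4)ccc(C(=O)O)c3[C@H]2COCc2ccccc2)ccc1OCc1ccccc1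
F13 | step 14 | 2-acetyl-3,5-bis(benzyloxy)phenyl ester of F12 (2R,3S) | COc1cc([C@@H]2Oc3c(OCc4ccccc4)ccc(C(=O)Oc4cc(OCc5ccccc5)cc(OCc5ccccc5)c4C(C)=O)c3[C@H]2COCc2ccccc2)ccc1OCc1ccccc1
F14 | step 14 | 1-[2,4-bis(benzyloxy)-6-hydroxyphenyl]-3-{(2R,3S)-7-(benzyloxy)-3-[(benzyloxy)methyl]-2-[4-(benzyloxy)-3-methoxyphenyl]-2,3-dihydro-1-benzofuran-4-yl}propane-1,3-dione | COc1cc([C@@H]2Oc3c(OCc4ccccc4)ccc(C(=O)CC(=O)c4c(O)cc(OCc5ccccc5)cc4OCc4ccccc4)c3[C@H]2COCc2ccccc2)ccc1OCc1ccccc1
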